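**Retrosynthetic overview**
1. Target 5 ⇒ both prenyl groups are cut off last (two aryl–CH2 bonds), giving 6,6'-dibromo-1,3'-biindole 3 and prenylboronic ester 4.
2. 3 ⇒ the N1–C3' bond is cut, giving 6-bromo-1H-indole 1 as the N–H partner and the C3 iodonium salt 2 as the electrophile.
3. 2 ⇒ 1 and a mesityl-λ3-iodane (C3–H functionalisation), so both halves of 3 come from the same bought indole.
4. No ring is built: both indole ring systems are bought intact. The order is iodonium formation, C–N union of the two indoles, then twofold prenylation.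

Assumption: the target has no stereocentre and the N1–C3' axis rotates freely, so it is achiral and no enantiomer has to be controlled.

**Route**

Step 1
Reactants: 1 6-bromo-1H-indole
Product: 2 (6-bromo-1H-indol-3-yl)(2,4,6-trimethylphenyl)iodonium 4-methylbenzenesulfonate
Conditions: MesI(OAc)2 (0.95 equiv), TsOH·H2O (0.95 equiv), MeCN, 25 °C, 15 min; then 1 (1.0 equiv), −20 → 0 °C, 1 h; Et2O added, salt filtered off and washed with Et2O
Reagents that add atoms: [bis(acetoxy)iodo]mesitylene, MesI(OAc)2, CC(=O)OI(OC(C)=O)c1c(C)cc(C)cc1C; 4-methylbenzenesulfonic acid monohydrate, TsOH·H2O, Cc1ccc(S(=O)(=O)O)cc1.O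
Why: Electrophilic aromatic substitution by a Koser-type reagent: MesI(OH)OTs, formed in the flask from MesI(OAc)2 and TsOH·H2O, attacks the most nucleophilic carbon (C3) of the indole and loses water to give the aryl(indolyl)iodonium tosylate; precipitation frees the salt from acetic acid and any unreacted oxidant before the second indole is added, and no stereocentre is formed.

Step 2
Reactants: 2 (6-bromo-1H-indol-3-yl)(2,4,6-trimethylphenyl)iodonium 4-methylbenzenesulfonate; 1 6-bromo-1H-indole (2.0 equiv, the excess is recovered)
Product: 3 6-bromo-3-(6-bromo-1H-indol-1-yl)-1H-indole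
Conditions: CuI (10 mol %), 1,10-phenanthroline (12 mol %), Cs2CO3 (3 equiv), DMF, 25 °C, 12 h
Reagents that add atoms: none
Why: Proposed new method: a head-to-tail N1–C3' union of two unprotected N–H indoles through an (indol-3-yl)(mesityl)iodonium salt – phenanthroline-ligated monovalent copper binds 1 as an N-bound indolide, adds oxidatively to the unhindered indolyl–iodine bond of 2 (the two ortho-methyl groups make mesityl the aryl that is not transferred) and the trivalent copper aryl amide reductively eliminates the C3'–N1 bond at the ipso carbon, so neither the C2 cine-substitution typical of 3-haloindolenines nor C3–C3' arylation is expected; under base 2 reacts as its N-deprotonated zwitterion, whose nitrogen is a poor ligand for copper, which together with the excess of 1 holds back self-coupling and trimer formation, and the C–Br bonds are inert to copper at 25 °C; closest known reaction type: copper-catalysed N-arylation of azoles with diaryliodonium and N-protected indolyl(aryl)iodonium salts (Ullmann–Goldberg type), not shown so far with an N–H indole as both the iodonium and the nucleophile partner.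

Step 3
Reactants: 3 6-bromo-3-(6-bromo-1H-indol-1-yl)-1H-indole; 4 4,4,5,5-tetramethyl-2-(3-methylbut-2-en-1-yl)-1,3,2-dioxaborolane (prenylboronic acid pinacol ester, 3.0 equiv; two molecules are incorporated)
Product: 5 6-(3-methylbut-2-en-1-yl)-3-[6-(3-methylbut-2-en-1-yl)-1H-indol-1-yl]-1H-indole
Conditions: PdCl2(IPent)(3-chloropyridine) (Pd-PEPPSI-IPent, IPent = 1,3-bis[2,6-di(pentan-3-yl)phenyl]imidazol-2-ylidene; 4 mol %), 5 M aq. KOH (6 equiv), THF, 70 °C, 24 h
Reagents that add atoms: none
Why: Twofold α-selective Suzuki–Miyaura allyl–aryl coupling, in which the very bulky NHC ligand holds palladium at the primary CH2 terminus of the allyl fragment before reductive elimination, so each C–Br bond gives the linear prenyl arene and not the reverse-prenyl isomer; the N–H, the free C2–H and the N1–C3' bond are stable to aqueous KOH, and no stereocentre is formed.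

**Compound list**
1 | 6-bromo-1H-indole | Brc1ccc2cc[nH]c2c1 | starting material
2 | (6-bromo-1H-indol-3-yl)(2,4,6-trimethylphenyl)iodonium 4-methylbenzenesulfonate | Cc1cc(C)c([I+]c2c[nH]c3cc(Br)ccc23)c(C)c1.Cc1ccc(S(=O)(=O)[O-])cc1 | intermediate
3 | 6-bromo-3-(6-bromo-1H-indol-1-yl)-1H-indole | Brc1ccc2c(-n3ccc4ccc(Br)cc43)c[nH]c2c1 | intermediate
4 | 4,4,5,5-tetramethyl-2-(3-methylbut-2-en-1-yl)-1,3,2-dioxaborolane | CC(C)=CCB1OC(C)(C)C(C)(C)O1 | starting material
5 | 6-(3-methylbut-2-en-1-yl)-3-[6-(3-methylbut-2-en-1-yl)-1H-indol-1-yl]-1H-indole | CC(C)=CCc1ccc2c(-n3ccc4ccc(CC=C(C)C)cc43)c[nH]c2c1 | target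

**Step count and risk**
Total step count: 3. Longest linear sequence: 3 (1 → 2 → 3 → 5).

The three steps most likely to fail, most risky first:

1. Step 2 (the proposed new step). Copper may arylate C3 of the incoming indole (giving a 3,3'-biindole) instead of nitrogen. The zwitterion of 2 may couple with itself, or 3 may couple again to a trimer. Fallback by known chemistry, setting out from 1 and coming back at 3: 1 is iodinated (I2, KOH, DMF, 25 °C) to 6-bromo-3-iodo-1H-indole F1. F1 is N-sulfonylated (NaH, TsCl, THF, 0 °C) to 6-bromo-3-iodo-1-(4-methylbenzenesulfonyl)-1H-indole F2. Ullmann–Goldberg coupling of F2 with 1 (CuI, trans-N,N'-dimethylcyclohexane-1,2-diamine, K3PO4, toluene, 90 °C; the C–I bond reacts well before either C–Br bond) gives 6-bromo-3-(6-bromo-1H-indol-1-yl)-1-(4-methylbenzenesulfonyl)-1H-indole F3. KOH in MeOH/THF at 60 °C removes the sulfonyl group and delivers 3.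

2. Step 1. Under acid the electrophilic iodane may oxidise or oligomerise the unprotected indole instead of giving 2, and the N–H iodonium salt may be hard to isolate. Fallback setting out from 1 and coming back at 2, which reverses the polarity of the activation (the indolide anion attacks the neutral diacetate, no acid present): 1 with MesI(OAc)2 and KOH in MeOH at 0 °C gives the sparingly soluble inner salt (6-bromoindol-1-id-3-yl)(2,4,6-trimethylphenyl)iodonium F4, which is filtered off. Protonation of F4 at nitrogen with TsOH·H2O (1.0 equiv) in MeCN at 0 °C gives 2.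

3. Step 3. Risks are partial formation of the branched (reverse-prenyl) isomer at one of the two sites, incomplete second coupling, and protodebromination. Fallback setting out from 3 and coming back at 5: twofold Suzuki–Miyaura coupling of 3 with allylboronic acid pinacol ester (Pd(PPh3)4, CsF, THF, 70 °C), where no regiochemical question arises, gives 6-(prop-2-en-1-yl)-3-[6-(prop-2-en-1-yl)-1H-indol-1-yl]-1H-indole F5. Twofold cross-metathesis of F5 with excess 2-methylbut-2-ene (second-generation Grubbs catalyst RuCl2(=CHPh)(H2IMes)(PCy3), CH2Cl2, 40 °C) turns each allyl group into a prenyl group and gives 5.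

**Further compounds**
F1 | step 2 | 6-bromo-3-iodo-1H-indole | Brc1ccc2c(I)c[nH]c2c1
F2 | step 2 | 6-bromo-3-iodo-1-(4-methylbenzenesulfonyl)-1H-indole | Cc1ccc(S(=O)(=O)n2cc(I)c3ccc(Br)cc32)cc1
F3 | step 2 | 6-bromo-3-(6-bromo-1H-indol-1-yl)-1-(4-methylbenzenesulfonyl)-1H-indole | Cc1ccc(S(=O)(=O)n2cc(-n3ccc4ccc(Br)cc43)c3ccc(Br)cc32)cc1
F4 | step 1 | (6-bromoindol-1-id-3-yl)(2,4,6-trimethylphenyl)iodonium (inner salt) | Cc1cc(C)c([I+]c2c[n-]c3cc(Br)ccc23)c(C)c1
F5 | step 3 | 6-(prop-2-en-1-yl)-3-[6-(prop-2-en-1-yl)-1H-indol-1-yl]-1H-indole | C=CCc1ccc2c(-n3ccc4ccc(CC=C)cc43)c[nH]c2c1
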